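**Retrosynthetic overview**

1. The last bond made is the ester C14–O–C(=O)–C8′ between diol lactone 25 (rings A and B) and left acid 51; the tert-butyl ester and the silyl groups are then removed.
2. Ring B (C4a–C9–O10–C11–C12=C13–C8a) is closed by ring-closing metathesis of a C13 vinyl group onto the 2-(tert-butoxycarbonyl)allyl ester of the C9 acid. Before that, C4a is inverted as an ester α-carbon while C13 is masked as an acetal.
3. The strategy rests on ring A: C4 (O and C14H2O) and C1 (isopropyl) are para with their carbon branches cis, and C4a/C8a carry C9 and C13. Ring A is therefore the ethano-plus-dienophile part of a bicyclo[2.2.2]octene made by Diels–Alder reaction of siloxydiene 2 with menthyloxyfuranone 6; ozone cuts its CH=C(CH3) bridge into C14 (CHO) and an acetyl group, the later isopropyl.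
4. In the left acid, C1′ and C6′ are antipodal to C8a and C1, so the same sequence is run from (−)-menthol to lactone 44. Hydrolysis, β-lactonisation of the C4-hydroxy C9-acid and loss of CO2 then turn ring A into the C2′=C3′ cyclohexene.
5. Ring order: ring A (step 4, as the bicyclooctene, bridge cut in step 5), then ring B (step 17). In the left series: ring (step 20), temporary lactone (step 33, opened in step 34), β-lactone (step 36, lost in step 37).

Key step: step 4

Labels: ring A = C1 (isopropyl), C2, C3, C4 (OH, C14H2O), C4a (C9), C8a (C13); ring B as in line 2, C15 = carboxyl on C12; left half C1′ (bears C7′H=C8′), C2′=C3′ (CH2OH), C6′ (isopropyl). TBS = tert-butyldimethylsilyl, TBDPS = tert-butyldiphenylsilyl.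
Assumption: the target is taken exactly as drawn, (1R,4S,4aR,8aR) in the lactone half and (1′R,6′S) in the left ring, which makes the two cis CH/isopropyl pairs antipodal; acids are liberated with dilute aqueous HCl and written in neutral form.

**Right half (from (+)-menthol)**

Step 1
Reactants: 1 3-methylcyclohex-2-en-1-one
Product: 2 1-(tert-butyldimethylsilyloxy)-3-methylcyclohexa-1,3-diene
Conditions: TBSCl, NaI, Et3N, MeCN, 50 °C; distilled from a trace of Et3N
Reagents that add atoms: tert-butyldimethylsilyl chloride, CC(C)(C)[Si](C)(C)Cl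
Why: Thermodynamic silyl dienol ether formation (soft enolisation with silyl iodide made in situ): the reversible iodide/ammonium medium should favour the linearly conjugated endocyclic 1-siloxy-1,3-diene over the cross-conjugated kinetic isomer, and the exocyclic isomer is s-trans-locked and inert in step 4.

Step 2
Reactants: 3 furfural
Product: 4 5-hydroxyfuran-2(5H)-one (racemic hemiacetal)
Conditions: O2, hν (visible), rose bengal (C20H2Cl4I4Na2O5, cat.), MeOH, 20 °C
Reagents that add atoms: oxygen, O=O
Why: Dye-sensitised photooxygenation: singlet oxygen adds [4+2] to the furan and methanolysis of the endoperoxide expels the formyl carbon as methyl formate, leaving the hydroxybutenolide.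

Step 3
Reactants: 4 5-hydroxyfuran-2(5H)-one; 5 (+)-menthol
Product: 6 (5S)-5-[(1S,2R,5S)-menthyloxy]furan-2(5H)-one
Conditions: (1S)-(+)-10-camphorsulfonic acid (cat.), toluene, reflux (Dean–Stark); crystallisation from hexane, mother liquor re-equilibrated with the acid
Reagents that add atoms: none
Why: Acid-catalysed acetal exchange of the pseudo-acid; the C5 epimers interconvert through the oxocarbenium ion and the (5S) epimer of the (+)-menthyl series is the crystalline one, so crystallisation-driven epimerisation should funnel the material to 6.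

Step 4
Reactants: 2 siloxydiene; 6 (5S)-menthyloxyfuranone
Product: 7 endo cycloadduct: 1-(TBSO)-5-methylbicyclo[2.2.2]oct-5-ene with a butyrolactone fused endo at C2–C3, lactone C=O (C9) on the carbon next to the siloxy bridgehead, menthyloxy acetal carbon (C13) on the other, menthyloxy anti to the bicycle
Conditions: toluene, 2,6-di-tert-butyl-4-methylphenol (trace), 100 °C, sealed tube
Reagents that add atoms: none
Why: A thermal, concerted, suprafacial Diels–Alder reaction of normal electron demand (diene HOMO raised by the 1-siloxy group, dienophile LUMO lowered by the lactone carbonyl) forms C4–C4a and C1–C8a in one asynchronous event; the closest known reaction type is the Diels–Alder addition of 5-menthyloxyfuran-2(5H)-one to siloxy dienes and of 1-oxygenated cyclohexa-1,3-dienes to acrylic dienophiles, which gives bicyclo[2.2.2]octenes. The ring that closes is the six-membered carbocycle C4–C4a–C8a–C1–C(CH3)=CH, by cycloaddition across the termini of the cyclic diene, whose own CH2–CH2 unit (C3–C2) makes the product bicyclic. C4 and C1 become the bridgeheads and are tied to each other by the ring; C4a and C8a are cis to each other because the cis dienophile adds suprafacially, syn to the new etheno bridge because the lactone carbonyl lies under the diene (endo rule), and of one absolute sense because the diene can reach only the face of the furanone opposite the menthyloxy group on the adjacent acetal carbon. The step needs regio-, endo- and facial selectivity: the regiochemistry is secured twice, since both the 1-siloxy and the 3-methyl group put the largest HOMO coefficient on the unsubstituted diene terminus (future C1), which bonds to the lactone β-carbon and leaves the siloxy terminus to bond to the α-carbon. Four stereocentres (C1, C4, C4a, C8a) and two C–C bonds result; C4a comes out cis to C13 and is corrected in step 11.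

Step 5
Reactants: 7 endo cycloadduct
Product: 9 keto aldehyde of ring A (acetyl on C1; formyl and OTBS on C4; menthyloxy lactone on C4a/C8a), via ozonide 8 (not isolated)
Conditions: O3, CH2Cl2, −78 °C; then PPh3, −78 → 20 °C
Reagents that add atoms: ozone, [O-][O+]=O
Why: Ozonolysis with reductive work-up: the only alkene is the CH=C(CH3) bridge, and its cleavage leaves CHO on C4 and acetyl on C1 on the same face of ring A without touching a stereocentre.

Step 6
Reactants: 9 keto aldehyde
Product: 10 hydroxy ketone (C14–OH)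
Conditions: NaBH4, EtOH/CH2Cl2, −78 °C; AcOH quench at −78 °C
Reagents that add atoms: none
Why: Chemoselective borohydride reduction: at −78 °C the α-oxygenated aldehyde should react far faster than the methyl ketone or the lactone, and the cold acid quench protonates the alkoxide before it can attack the cis lactone carbonyl.

Step 7
Reactants: 10 hydroxy ketone
Product: 11 C14 TBDPS ether
Conditions: TBDPSCl, imidazole, DMAP (cat.), DMF, 20 °C
Reagents that add atoms: tert-butyl(chloro)diphenylsilane, CC(C)(C)[Si](Cl)(c1ccccc1)c1ccccc1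
Why: Silyl ether formation on the primary alcohol, so that it can neither lactonise onto C9 nor bridge to C13 later; TBDPS should tolerate both the acidic methanolysis and methoxide.

Step 8
Reactants: 11 methyl ketone
Product: 12 C1 isopropenyl compound
Conditions: Zn, CH2Br2, TiCl4, THF/CH2Cl2, 0 → 20 °C
Reagents that add atoms: dibromomethane, BrCBr
Why: Takai–Lombardo methylenation: the non-basic gem-dimetallic reagent methylenates the ketone without enolising C1 (whose acetyl group is cis to three other ring substituents and could epimerise under basic ylide conditions) and leaves the lactone alone.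

Step 9
Reactants: 12 isopropenyl compound
Product: 13 C1 isopropyl lactone acetal
Conditions: H2 (1 atm), 10% Pd/C, EtOAc, 20 °C
Reagents that add atoms: none
Why: Heterogeneous catalytic hydrogenation of the 1,1-disubstituted alkene; no stereocentre is created and nothing else is reducible.

Step 10
Reactants: 13 lactone acetal
Product: 14 cis methyl ester dimethyl acetal (C9 ester cis to C13)
Conditions: MeOH, HC(OMe)3, TsOH·H2O (0.2 equiv), 60 °C
Reagents that add atoms: methanol, CO; trimethyl orthoformate, COC(OC)OC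
Why: Acid-catalysed alcoholysis of the pseudo-ester (acetal exchange at C13, then Fischer-type opening at C9) driven by orthoformate removal of water; the auxiliary is released and C13 is masked, so that only C4a remains enolisable.

Step 11
Reactants: 14 cis ester acetal
Product: 15 trans methyl ester dimethyl acetal (C4a epimer; C9 on the face of the C4 oxygen)
Conditions: NaOMe (0.5 equiv), MeOH, 50 °C
Reagents that add atoms: none
Why: Thermodynamic ester epimerisation through the enolate: the cis isomer must hold either C13/C14 or C9/isopropyl 1,3-diaxial, whereas the trans isomer has a chair with C9, C13 and C14 all equatorial, so the equilibrium should lie on the side of 15, and C8a is not acidic while C13 is an acetal.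

Step 12
Reactants: 15 trans ester acetal
Product: 16 trans ester aldehyde (C13 = CHO)
Conditions: 1 M aq. HCl, THF, 20 °C
Reagents that add atoms: water, O
Why: Acid-catalysed acetal hydrolysis; the silyl ethers and the methyl ester should survive brief dilute acid.

Step 13
Reactants: 16 ester aldehyde
Product: 17 vinyl methyl ester (C13 = CH=CH2)
Conditions: Ph3PCH3Br, KN(SiMe3)2, THF, −78 → 0 °C
Reagents that add atoms: methyltriphenylphosphonium bromide, C[P+](c1ccccc1)(c1ccccc1)c1ccccc1.[Br-]
Why: Wittig methylenation at low temperature; addition to the aldehyde should outrun enolisation at C8a, and the hindered ester is inert.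

Step 14
Reactants: 17 vinyl methyl ester
Product: 18 vinyl acid (C9 = CO2H)
Conditions: n-PrSLi, HMPA, 25 °C; dilute aq. HCl work-up
Reagents that add atoms: none
Why: SN2 dealkylation of the methyl ester by thiolate at the methyl carbon, which does not depend on access to the heavily shielded C9 carbonyl that would defeat saponification.

Step 15
Reactants: 18 vinyl acid
Product: 21 vinyl hydroxy acid (C4–OH; C14–OTBS; C9 acid), via diol acid 19 (not isolated), via silyl ester 20 (not isolated)
Conditions: Bu4NF, THF, 60 °C; evaporate; TBSCl, imidazole, DMF, 25 °C; then K2CO3, MeOH/H2O, 0 °C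
Reagents that add atoms: tert-butyldimethylsilyl chloride, CC(C)(C)[Si](C)(C)Cl
Why: Fluoride desilylation then selective resilylation: at this stage nothing is base-sensitive, so hot fluoride can remove the tertiary TBS ether as well, TBSCl then caps only the primary hydroxyl and the carboxyl, and carbonate methanolysis frees the acid, the C14 hydroxyl never meeting an electrophilic C9.

Step 16
Reactants: 21 vinyl hydroxy acid; 22 tert-butyl 2-(bromomethyl)acrylate
Product: 23 diene ester (C9 2-(tert-butoxycarbonyl)allyl ester)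
Conditions: Cs2CO3, DMF, 0 → 25 °C
Reagents that add atoms: none
Why: O-Alkylation of the cesium carboxylate by the allylic bromide (SN2 and SN2′ give the same ester); the tertiary alcohol is not alkylated.

Step 17
Reactants: 23 diene ester
Product: 24 ring-B lactone (tert-butyl ester at C15; C14–OTBS; C4–OH)
Conditions: second-generation Hoveyda–Grubbs catalyst RuCl2(H2IMes)(=CH-C6H4-2-OiPr) (10 mol %), toluene (5 mM), 80 °C
Reagents that add atoms: none
Why: Ring-closing metathesis to the seven-membered ring B: the monosubstituted C13 vinyl loads the catalyst and closes onto the tethered 1,1-disubstituted acrylate with loss of ethene, and the ring forces C8a and C11 cis on C12=C13, as in the target.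

Step 18
Reactants: 24 ring-B lactone
Product: 25 diol lactone (C14–OH and C4–OH free)
Conditions: HF·pyridine, pyridine, THF, 0 °C; used at once
Reagents that add atoms: none
Why: Fluoride desilylation under buffered, weakly acidic conditions removes the primary TBS ether and leaves the esters alone; 25 is not stored because its hydroxyl is γ to the lactone carbonyl.

**Left half (mirror-image series from (−)-menthol)**

Step 19
Reactants: 4 5-hydroxyfuran-2(5H)-one; 26 (−)-menthol
Product: 27 (5R)-5-[(1R,2S,5R)-menthyloxy]furan-2(5H)-one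
Conditions: (1S)-(+)-10-camphorsulfonic acid (cat.), toluene, reflux (Dean–Stark); crystallisation from hexane, mother liquor re-equilibrated
Reagents that add atoms: none
Why: Acid-catalysed acetal exchange with crystallisation-driven epimerisation, as in step 3; in the (−)-menthyl series the (5R) epimer is the crystalline one.

Step 20
Reactants: 2 siloxydiene; 27 (5R)-menthyloxyfuranone
Product: 28 enantiomer of cycloadduct 7
Conditions: toluene, 2,6-di-tert-butyl-4-methylphenol (trace), 100 °C, sealed tube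
Reagents that add atoms: none
Why: The same endo, regio- and face-selective Diels–Alder reaction as step 4; the antipodal acetal centre turns the diene to the other face, so all four new centres are mirrored.

Step 21
Reactants: 28 cycloadduct
Product: 30 enantiomer of keto aldehyde 9, via ozonide 29 (not isolated)
Conditions: O3, CH2Cl2, −78 °C; then PPh3, −78 → 20 °C
Reagents that add atoms: ozone, [O-][O+]=O
Why: Ozonolysis with reductive work-up of the only alkene, as in step 5.

Step 22
Reactants: 30 keto aldehyde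
Product: 31 enantiomer of hydroxy ketone 10
Conditions: NaBH4, EtOH/CH2Cl2, −78 °C; AcOH quench at −78 °C
Reagents that add atoms: none
Why: Chemoselective borohydride reduction of the aldehyde beside the methyl ketone and the lactone, as in step 6.

Step 23
Reactants: 31 hydroxy ketone
Product: 32 enantiomer of TBDPS ether 11
Conditions: TBDPSCl, imidazole, DMAP (cat.), DMF, 20 °C
Reagents that add atoms: tert-butyl(chloro)diphenylsilane, CC(C)(C)[Si](Cl)(c1ccccc1)c1ccccc1
Why: Silyl ether formation on the primary alcohol, as in step 7.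

Step 24
Reactants: 32 methyl ketone
Product: 33 enantiomer of isopropenyl compound 12
Conditions: Zn, CH2Br2, TiCl4, THF/CH2Cl2, 0 → 20 °C
Reagents that add atoms: dibromomethane, BrCBr
Why: Takai–Lombardo methylenation under non-basic conditions, as in step 8.

Step 25
Reactants: 33 isopropenyl compound
Product: 34 enantiomer of lactone acetal 13
Conditions: H2 (1 atm), 10% Pd/C, EtOAc, 20 °C
Reagents that add atoms: none
Why: Catalytic hydrogenation of the 1,1-disubstituted alkene, as in step 9.

Step 26
Reactants: 34 lactone acetal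
Product: 35 enantiomer of cis ester acetal 14
Conditions: MeOH, HC(OMe)3, TsOH·H2O (0.2 equiv), 60 °C
Reagents that add atoms: methanol, CO; trimethyl orthoformate, COC(OC)OC
Why: Acid-catalysed alcoholysis of the pseudo-ester with release of (−)-menthol, as in step 10.

Step 27
Reactants: 35 cis ester acetal
Product: 36 enantiomer of trans ester acetal 15
Conditions: NaOMe (0.5 equiv), MeOH, 50 °C
Reagents that add atoms: none
Why: Thermodynamic ester epimerisation at C4a, as in step 11; it is needed here because it places the C9 carboxyl cis to the C4 oxygen, the arrangement that β-lactonisation in step 36 requires.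

Step 28
Reactants: 36 trans ester acetal
Product: 37 enantiomer of ester aldehyde 16
Conditions: 1 M aq. HCl, THF, 20 °C
Reagents that add atoms: water, O
Why: Acid-catalysed acetal hydrolysis, as in step 12.

Step 29
Reactants: 37 ester aldehyde
Product: 38 enantiomer of vinyl ester 17
Conditions: Ph3PCH3Br, KN(SiMe3)2, THF, −78 → 0 °C
Reagents that add atoms: methyltriphenylphosphonium bromide, C[P+](c1ccccc1)(c1ccccc1)c1ccccc1.[Br-]
Why: Wittig methylenation, as in step 13.

Step 30
Reactants: 38 vinyl methyl ester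
Product: 39 enantiomer of vinyl acid 18
Conditions: n-PrSLi, HMPA, 25 °C; dilute aq. HCl work-up
Reagents that add atoms: none
Why: SN2 dealkylation of the hindered methyl ester by thiolate, as in step 14.

Step 31
Reactants: 39 vinyl acid
Product: 42 enantiomer of hydroxy acid 21, via diol acid 40 (not isolated), via silyl ester 41 (not isolated)
Conditions: Bu4NF, THF, 60 °C; evaporate; TBSCl, imidazole, DMF, 25 °C; then K2CO3, MeOH/H2O, 0 °C
Reagents that add atoms: tert-butyldimethylsilyl chloride, CC(C)(C)[Si](C)(C)Cl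
Why: Fluoride desilylation and selective resilylation, as in step 15; the tertiary hydroxyl is freed here because it must be free for step 36.

Step 32
Reactants: 42 vinyl hydroxy acid; 22 tert-butyl 2-(bromomethyl)acrylate
Product: 43 enantiomer of diene ester 23
Conditions: Cs2CO3, DMF, 0 → 25 °C
Reagents that add atoms: none
Why: O-Alkylation of the cesium carboxylate, as in step 16; the C9 carboxyl serves here as a traceless tether for the acrylate.

Step 33
Reactants: 43 diene ester
Product: 44 enantiomer of ring-B lactone 24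
Conditions: second-generation Hoveyda–Grubbs catalyst RuCl2(H2IMes)(=CH-C6H4-2-OiPr) (10 mol %), toluene (5 mM), 80 °C
Reagents that add atoms: none
Why: Ring-closing metathesis, as in step 17; the ring fixes the geometry in which the ring carbon is cis to the CH2O group and trans to the ester, as required for C7′=C8′.

Step 34
Reactants: 44 lactone
Product: 45 seco hydroxy acid (C9 acid; C4–OH; C14–OTBS; free allylic CH2OH on the (E)-enoate)
Conditions: LiOH·H2O, THF/H2O (3:1), 0 → 25 °C; dilute aq. HCl to pH 4 at 0 °C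
Reagents that add atoms: lithium hydroxide, [Li+].[OH-]
Why: Saponification of the seven-membered lactone, whose ester is held in the reactive cis conformation, so that hydroxide attack at C9 should outrun both cleavage of the tert-butyl enoate and conjugate addition at the hindered C13.

Step 35
Reactants: 45 seco hydroxy acid
Product: 47 bis-TBS β-hydroxy acid, via silyl ester 46 (not isolated)
Conditions: TBSCl, imidazole, DMF, 25 °C; then K2CO3, MeOH/H2O, 0 °C
Reagents that add atoms: tert-butyldimethylsilyl chloride, CC(C)(C)[Si](C)(C)Cl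
Why: Silylation of the primary allylic hydroxyl and the carboxyl (the tertiary hydroxyl is too hindered), then carbonate methanolysis of the silyl ester.

Step 36
Reactants: 47 β-hydroxy acid
Product: 48 cis-fused β-lactone (C4–O–C9(=O)–C4a)
Conditions: PhSO2Cl, pyridine, 0 → 5 °C
Reagents that add atoms: none
Why: β-Lactonisation of a β-hydroxy acid by carboxyl activation (mixed carboxylic–sulfonic anhydride): the tertiary hydroxyl, cis to C9 since step 27, closes the four-membered ring with retention at both centres.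

Step 37
Reactants: 48 β-lactone
Product: 49 tert-butyl (E)-2-[(TBSO)methyl]-3-[(1R,6S)-3-[(TBSO)methyl]-6-isopropylcyclohex-2-en-1-yl]acrylate
Conditions: xylene, 140 °C, sealed tube
Reagents that add atoms: none
Why: Thermal decarboxylation of the β-lactone (formal [2+2] cycloreversion): CO2 leaves from exactly the two carbons that carried the oxygen and C9, so the ring alkene appears regiospecifically at C2′=C3′ and neither C1′ nor C6′ is touched.

Step 38
Reactants: 49 tert-butyl ester
Product: 51 left acid, via trimethylsilyl ester 50 (not isolated)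
Conditions: TMSOTf, 2,6-lutidine, CH2Cl2, 0 °C; pH 5 aqueous buffer work-up
Reagents that add atoms: none
Why: Silyl-triflate cleavage of a tert-butyl ester: O-silylation of the ester carbonyl triggers loss of isobutene under non-protic conditions that spare the allylic TBS ethers, and the trimethylsilyl ester hydrolyses on work-up.

**Union and release**

Step 39
Reactants: 51 left acid; 25 diol lactone
Product: 53 coupled ester (C14–O–C(=O)–C8′), via mixed anhydride 52 (not isolated)
Conditions: 2,4,6-trichlorobenzoyl chloride, Et3N, THF, 0 → 25 °C; then 25, DMAP, toluene, 25 °C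
Reagents that add atoms: none
Why: Yamaguchi esterification: the mixed anhydride acylates the primary C14 hydroxyl through the acylpyridinium ion, and the tertiary C4 hydroxyl does not compete.

Step 40
Reactants: 53 coupled ester
Product: 55 CNP0361406.11, via silylated ester 54 (not isolated)
Conditions: TMSOTf, 2,6-lutidine, CH2Cl2, 0 °C; then HF·pyridine, THF/pyridine, 0 → 25 °C
Reagents that add atoms: none
Why: Silyl-triflate cleavage of the tert-butyl ester (with transient O-silylation of the tertiary alcohol) followed by global fluoride desilylation; neither stage touches a stereocentre or the three ester linkages.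

**Compound list**

1 | 3-methylcyclohex-2-en-1-one | CC1=CC(=O)CCC1 | starting material
2 | 1-(tert-butyldimethylsilyloxy)-3-methylcyclohexa-1,3-diene | CC1=CCCC(O[Si](C)(C)C(C)(C)C)=C1 | intermediate
3 | furfural | O=Cc1ccco1 | starting material
4 | 5-hydroxyfuran-2(5H)-one (racemic) | O=C1OC(O)C=C1 | intermediate
5 | (+)-menthol, (1S,2R,5S) | CC(C)[C@H]1CC[C@H](C)C[C@@H]1O | starting material
6 | (5S)-5-[(1S,2R,5S)-menthyloxy]furan-2(5H)-one | O=C1O[C@H](O[C@H]2C[C@@H](C)CC[C@@H]2C(C)C)C=C1 | intermediate
7 | endo cycloadduct, bridgehead TBS ether, menthyloxy lactone | CC1=C[C@]2(O[Si](C)(C)C(C)(C)C)CC[C@H]1[C@H]1[C@@H]2C(=O)O[C@@H]1O[C@H]1C[C@@H](C)CC[C@@H]1C(C)C | intermediate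
8 | ozonide of 7 (1,2,4-trioxolane across the former alkene, mixture at the two trioxolane carbons) | CC1(O3)OOC3[C@]2(O[Si](C)(C)C(C)(C)C)CC[C@H]1[C@H]1[C@@H]2C(=O)O[C@@H]1O[C@H]1C[C@@H](C)CC[C@@H]1C(C)C | intermediate
9 | keto aldehyde: C1 acetyl and C4 formyl cis, C4 OTBS, cis-fused menthyloxy lactone on C4a/C8a | CC(=O)[C@H]1CC[C@@](O[Si](C)(C)C(C)(C)C)(C=O)[C@H]2C(=O)O[C@H](O[C@H]3C[C@@H](C)CC[C@@H]3C(C)C)[C@@H]12 | intermediate
10 | hydroxy ketone (C14–OH) | CC(=O)[C@H]1CC[C@@](O[Si](C)(C)C(C)(C)C)(CO)[C@H]2C(=O)O[C@H](O[C@H]3C[C@@H](C)CC[C@@H]3C(C)C)[C@@H]12 | intermediate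
11 | C14 TBDPS ether of 10 | CC(=O)[C@H]1CC[C@@](O[Si](C)(C)C(C)(C)C)(CO[Si](c4ccccc4)(c5ccccc5)C(C)(C)C)[C@H]2C(=O)O[C@H](O[C@H]3C[C@@H](C)CC[C@@H]3C(C)C)[C@@H]12 | intermediate
12 | C1 isopropenyl lactone acetal | CC(=C)[C@H]1CC[C@@](O[Si](C)(C)C(C)(C)C)(CO[Si](c4ccccc4)(c5ccccc5)C(C)(C)C)[C@H]2C(=O)O[C@H](O[C@H]3C[C@@H](C)CC[C@@H]3C(C)C)[C@@H]12 | intermediate
13 | C1 isopropyl lactone acetal | CC(C)[C@H]1CC[C@@](O[Si](C)(C)C(C)(C)C)(CO[Si](c4ccccc4)(c5ccccc5)C(C)(C)C)[C@H]2C(=O)O[C@H](O[C@H]3C[C@@H](C)CC[C@@H]3C(C)C)[C@@H]12 | intermediate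
14 | cis methyl ester dimethyl acetal (C9 cis to C13) | CC(C)[C@H]1CC[C@@](O[Si](C)(C)C(C)(C)C)(CO[Si](c2ccccc2)(c3ccccc3)C(C)(C)C)[C@@H](C(=O)OC)[C@H]1C(OC)OC | intermediate
15 | trans methyl ester dimethyl acetal (C4a epimer of 14) | CC(C)[C@H]1CC[C@@](O[Si](C)(C)C(C)(C)C)(CO[Si](c2ccccc2)(c3ccccc3)C(C)(C)C)[C@H](C(=O)OC)[C@H]1C(OC)OC | intermediate
16 | trans ester aldehyde | CC(C)[C@H]1CC[C@@](O[Si](C)(C)C(C)(C)C)(CO[Si](c2ccccc2)(c3ccccc3)C(C)(C)C)[C@H](C(=O)OC)[C@H]1C=O | intermediate
17 | vinyl methyl ester | CC(C)[C@H]1CC[C@@](O[Si](C)(C)C(C)(C)C)(CO[Si](c2ccccc2)(c3ccccc3)C(C)(C)C)[C@H](C(=O)OC)[C@H]1C=C | intermediate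
18 | vinyl acid | CC(C)[C@H]1CC[C@@](O[Si](C)(C)C(C)(C)C)(CO[Si](c2ccccc2)(c3ccccc3)C(C)(C)C)[C@H](C(=O)O)[C@H]1C=C | intermediate
19 | diol acid (C4–OH, C14–OH, C9 acid, C13 vinyl) | CC(C)[C@H]1CC[C@@](O)(CO)[C@H](C(=O)O)[C@H]1C=C | intermediate
20 | C14 TBS ether TBS ester of 19 | CC(C)[C@H]1CC[C@@](O)(CO[Si](C)(C)C(C)(C)C)[C@H](C(=O)O[Si](C)(C)C(C)(C)C)[C@H]1C=C | intermediate
21 | vinyl hydroxy acid (C4–OH, C14–OTBS) | CC(C)[C@H]1CC[C@@](O)(CO[Si](C)(C)C(C)(C)C)[C@H](C(=O)O)[C@H]1C=C | intermediate
22 | tert-butyl 2-(bromomethyl)acrylate | C=C(CBr)C(=O)OC(C)(C)C | starting material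
23 | diene ester (C9 2-(tert-butoxycarbonyl)allyl ester) | CC(C)[C@H]1CC[C@@](O)(CO[Si](C)(C)C(C)(C)C)[C@H](C(=O)OCC(=C)C(=O)OC(C)(C)C)[C@H]1C=C | intermediate
24 | ring-B lactone, C15 tert-butyl ester, C14–OTBS | CC(C)[C@H]1CC[C@@](O)(CO[Si](C)(C)C(C)(C)C)[C@@H]2C(=O)OCC(C(=O)OC(C)(C)C)=C[C@@H]12 | intermediate
25 | diol lactone, C15 tert-butyl ester | CC(C)[C@H]1CC[C@@](O)(CO)[C@@H]2C(=O)OCC(C(=O)OC(C)(C)C)=C[C@@H]12 | intermediate
26 | (−)-menthol, (1R,2S,5R) | CC(C)[C@@H]1CC[C@@H](C)C[C@H]1O | starting material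
27 | (5R)-5-[(1R,2S,5R)-menthyloxy]furan-2(5H)-one | O=C1O[C@@H](O[C@@H]2C[C@H](C)CC[C@H]2C(C)C)C=C1 | intermediate
28 | enantiomer of 7 | CC1=C[C@@]2(O[Si](C)(C)C(C)(C)C)CC[C@@H]1[C@@H]1[C@H]2C(=O)O[C@H]1O[C@@H]1C[C@H](C)CC[C@H]1C(C)C | intermediate
29 | enantiomer of ozonide 8 | CC1(O3)OOC3[C@@]2(O[Si](C)(C)C(C)(C)C)CC[C@@H]1[C@@H]1[C@H]2C(=O)O[C@H]1O[C@@H]1C[C@H](C)CC[C@H]1C(C)C | intermediate
30 | enantiomer of 9 | CC(=O)[C@@H]1CC[C@](O[Si](C)(C)C(C)(C)C)(C=O)[C@@H]2C(=O)O[C@@H](O[C@@H]3C[C@H](C)CC[C@H]3C(C)C)[C@H]12 | intermediate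
31 | enantiomer of 10 | CC(=O)[C@@H]1CC[C@](O[Si](C)(C)C(C)(C)C)(CO)[C@@H]2C(=O)O[C@@H](O[C@@H]3C[C@H](C)CC[C@H]3C(C)C)[C@H]12 | intermediate
32 | enantiomer of 11 | CC(=O)[C@@H]1CC[C@](O[Si](C)(C)C(C)(C)C)(CO[Si](c4ccccc4)(c5ccccc5)C(C)(C)C)[C@@H]2C(=O)O[C@@H](O[C@@H]3C[C@H](C)CC[C@H]3C(C)C)[C@H]12 | intermediate
33 | enantiomer of 12 | CC(=C)[C@@H]1CC[C@](O[Si](C)(C)C(C)(C)C)(CO[Si](c4ccccc4)(c5ccccc5)C(C)(C)C)[C@@H]2C(=O)O[C@@H](O[C@@H]3C[C@H](C)CC[C@H]3C(C)C)[C@H]12 | intermediate
34 | enantiomer of 13 | CC(C)[C@@H]1CC[C@](O[Si](C)(C)C(C)(C)C)(CO[Si](c4ccccc4)(c5ccccc5)C(C)(C)C)[C@@H]2C(=O)O[C@@H](O[C@@H]3C[C@H](C)CC[C@H]3C(C)C)[C@H]12 | intermediate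
35 | enantiomer of 14 | CC(C)[C@@H]1CC[C@](O[Si](C)(C)C(C)(C)C)(CO[Si](c2ccccc2)(c3ccccc3)C(C)(C)C)[C@H](C(=O)OC)[C@@H]1C(OC)OC | intermediate
36 | enantiomer of 15 | CC(C)[C@@H]1CC[C@](O[Si](C)(C)C(C)(C)C)(CO[Si](c2ccccc2)(c3ccccc3)C(C)(C)C)[C@@H](C(=O)OC)[C@@H]1C(OC)OC | intermediate
37 | enantiomer of 16 | CC(C)[C@@H]1CC[C@](O[Si](C)(C)C(C)(C)C)(CO[Si](c2ccccc2)(c3ccccc3)C(C)(C)C)[C@@H](C(=O)OC)[C@@H]1C=O | intermediate
38 | enantiomer of 17 | CC(C)[C@@H]1CC[C@](O[Si](C)(C)C(C)(C)C)(CO[Si](c2ccccc2)(c3ccccc3)C(C)(C)C)[C@@H](C(=O)OC)[C@@H]1C=C | intermediate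
39 | enantiomer of 18 | CC(C)[C@@H]1CC[C@](O[Si](C)(C)C(C)(C)C)(CO[Si](c2ccccc2)(c3ccccc3)C(C)(C)C)[C@@H](C(=O)O)[C@@H]1C=C | intermediate
40 | enantiomer of 19 | CC(C)[C@@H]1CC[C@](O)(CO)[C@@H](C(=O)O)[C@@H]1C=C | intermediate
41 | enantiomer of 20 | CC(C)[C@@H]1CC[C@](O)(CO[Si](C)(C)C(C)(C)C)[C@@H](C(=O)O[Si](C)(C)C(C)(C)C)[C@@H]1C=C | intermediate
42 | enantiomer of 21 | CC(C)[C@@H]1CC[C@](O)(CO[Si](C)(C)C(C)(C)C)[C@@H](C(=O)O)[C@@H]1C=C | intermediate
43 | enantiomer of 23 | CC(C)[C@@H]1CC[C@](O)(CO[Si](C)(C)C(C)(C)C)[C@@H](C(=O)OCC(=C)C(=O)OC(C)(C)C)[C@@H]1C=C | intermediate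
44 | enantiomer of 24 | CC(C)[C@@H]1CC[C@](O)(CO[Si](C)(C)C(C)(C)C)[C@H]2C(=O)OCC(C(=O)OC(C)(C)C)=C[C@H]12 | intermediate
45 | seco hydroxy acid: C9 acid, C4–OH, C14–OTBS, (E)-enoate with free CH2OH cis to the ring | CC(C)[C@@H]1CC[C@](O)(CO[Si](C)(C)C(C)(C)C)[C@@H](C(=O)O)[C@@H]1/C=C(\CO)C(=O)OC(C)(C)C | intermediate
46 | bis-TBS ether TBS ester of 45 | CC(C)[C@@H]1CC[C@](O)(CO[Si](C)(C)C(C)(C)C)[C@@H](C(=O)O[Si](C)(C)C(C)(C)C)[C@@H]1/C=C(\CO[Si](C)(C)C(C)(C)C)C(=O)OC(C)(C)C | intermediate
47 | bis-TBS β-hydroxy acid | CC(C)[C@@H]1CC[C@](O)(CO[Si](C)(C)C(C)(C)C)[C@@H](C(=O)O)[C@@H]1/C=C(\CO[Si](C)(C)C(C)(C)C)C(=O)OC(C)(C)C | intermediate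
48 | cis-fused β-lactone | CC(C)[C@@H]1CC[C@@]2(CO[Si](C)(C)C(C)(C)C)OC(=O)[C@H]2[C@@H]1/C=C(\CO[Si](C)(C)C(C)(C)C)C(=O)OC(C)(C)C | intermediate
49 | tert-butyl (E)-2-[(TBSO)methyl]-3-[(1R,6S)-3-[(TBSO)methyl]-6-isopropylcyclohex-2-en-1-yl]acrylate | CC(C)(C)OC(=O)/C(=C/[C@H]1C=C(CO[Si](C)(C)C(C)(C)C)CC[C@H]1C(C)C)CO[Si](C)(C)C(C)(C)C | intermediate
50 | trimethylsilyl ester corresponding to 49 | C[Si](C)(C)OC(=O)/C(=C/[C@H]1C=C(CO[Si](C)(C)C(C)(C)C)CC[C@H]1C(C)C)CO[Si](C)(C)C(C)(C)C | intermediate
51 | left acid, (E)-2-[(TBSO)methyl]-3-[(1R,6S)-3-[(TBSO)methyl]-6-isopropylcyclohex-2-en-1-yl]acrylic acid | OC(=O)/C(=C/[C@H]1C=C(CO[Si](C)(C)C(C)(C)C)CC[C@H]1C(C)C)CO[Si](C)(C)C(C)(C)C | intermediate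
52 | mixed anhydride of 51 with 2,4,6-trichlorobenzoic acid | O=C(OC(=O)/C(=C/[C@H]1C=C(CO[Si](C)(C)C(C)(C)C)CC[C@H]1C(C)C)CO[Si](C)(C)C(C)(C)C)c1c(Cl)cc(Cl)cc1Cl | intermediate
53 | coupled ester: C14 ester of 25 with 51 | CC(C)[C@H]1CC[C@@](O)(COC(=O)/C(=C/[C@H]2C=C(CO[Si](C)(C)C(C)(C)C)CC[C@H]2C(C)C)CO[Si](C)(C)C(C)(C)C)[C@@H]2C(=O)OCC(C(=O)OC(C)(C)C)=C[C@@H]12 | intermediate
54 | C15 trimethylsilyl ester, C4 trimethylsilyl ether of the bis-TBS compound | CC(C)[C@H]1CC[C@@](O[Si](C)(C)C)(COC(=O)/C(=C/[C@H]2C=C(CO[Si](C)(C)C(C)(C)C)CC[C@H]2C(C)C)CO[Si](C)(C)C(C)(C)C)[C@@H]2C(=O)OCC(C(=O)O[Si](C)(C)C)=C[C@@H]12 | intermediate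
55 | CNP0361406.11 | CC(C)[C@H]1CC[C@@](O)(COC(=O)/C(=C/[C@H]2C=C(CO)CC[C@H]2C(C)C)CO)[C@@H]2C(=O)OCC(C(=O)O)=C[C@@H]12 | target

**Step count and risks**

Total step count: 40. Longest linear sequence: 23 steps (3 → 4 → 27 → … → 51 → 53 → 55; steps 2, 19–38, 39, 40).

Steps most likely to fail:

1. Step 4 (and its mirror, step 20). At the temperature the cycloaddition needs, the dienol ether may isomerise (1,5-hydrogen shift, or drift to the cross-conjugated 2-siloxy isomer) faster than it adds, and endo or regiocontrol may erode. The fallback builds the same two bonds in two polar steps at −78 °C. It sets out from 2 and 6: TBSOTf (cat.), CH2Cl2, −78 °C should give a vinylogous Mukaiyama–Michael addition of the γ-carbon of 2 to the β-carbon of 6, anti to the menthyloxy group, leading to the enone silyl ketene acetal F1. TiCl4, CH2Cl2, −78 → −20 °C should then close the ketene acetal onto the enone carbonyl (intramolecular Mukaiyama aldol) to the bridgehead alcohol F2 after aqueous work-up. TBSOTf, 2,6-lutidine resilylates F2, and the fallback comes back to the route at 7.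

2. Step 10 (and its mirror, step 26). The cis-fused pseudo-ester may only exchange its alkoxy group (menthyloxy for methoxy) and resist opening at the shielded C9 carbonyl, or the silyl ethers may be lost on forcing. The fallback sets out from 13: aqueous CF3CO2H in THF should hydrolyse the acetal to the lactol F3 with release of menthol. Me3SiCHN2 in MeOH/toluene methylates the open-chain acid tautomer under neutral conditions to the cis ester aldehyde F4. HC(OMe)3, MeOH and pyridinium p-toluenesulfonate then acetalise the aldehyde, and the fallback comes back at 14.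

3. Step 39. The strained lactone carbonyl C9 may be transferred to the freed C14 hydroxyl (trans-fused γ-lactone, C11–OH released) before or during acylation, and γ-deprotonation of the activated acid (vinylketene) would cost the C1′ configuration. The fallback makes the inter-fragment ester before ring B exists. It sets out from 17, where C9 is a shielded acyclic methyl ester: HF·pyridine removes the TBDPS group to give the alcohol F5. Acid 51 with EDC·HCl and DMAP/DMAP·HCl (Steglich conditions) gives the ester F6; LiI in pyridine at reflux (SN2 demethylation) gives the acid F7. Bromide 22 with Cs2CO3 in DMF gives the diene F8, and ring-closing metathesis with the catalyst of step 17 gives the lactone F9. Under the conditions of step 40, with longer fluoride exposure for the tertiary TBS ether, the fallback comes back to the route at 55.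

**Further compounds**

F1 | step 4 | enone silyl ketene acetal (Michael adduct) | CC1=CC(=O)CC[C@H]1[C@H]1C=C(O[Si](C)(C)C(C)(C)C)O[C@@H]1O[C@H]1C[C@@H](C)CC[C@@H]1C(C)C
F2 | step 4 | bridgehead alcohol (desilyl 7) | CC1=C[C@]2(O)CC[C@H]1[C@H]1[C@@H]2C(=O)O[C@@H]1O[C@H]1C[C@@H](C)CC[C@@H]1C(C)C
F3 | step 10 | cis-fused lactol (hydroxy lactone, mixture at the lactol carbon) | CC(C)[C@H]1CC[C@@](O[Si](C)(C)C(C)(C)C)(CO[Si](c4ccccc4)(c5ccccc5)C(C)(C)C)[C@H]2C(=O)OC(O)[C@@H]12
F4 | step 10 | cis methyl ester aldehyde | CC(C)[C@H]1CC[C@@](O[Si](C)(C)C(C)(C)C)(CO[Si](c2ccccc2)(c3ccccc3)C(C)(C)C)[C@@H](C(=O)OC)[C@H]1C=O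
F5 | step 39 | C14 alcohol of vinyl methyl ester (C4–OTBS kept) | CC(C)[C@H]1CC[C@@](O[Si](C)(C)C(C)(C)C)(CO)[C@H](C(=O)OC)[C@H]1C=C
F6 | step 39 | C14 ester of F5 with 51 | CC(C)[C@H]1CC[C@@](O[Si](C)(C)C(C)(C)C)(COC(=O)/C(=C/[C@H]2C=C(CO[Si](C)(C)C(C)(C)C)CC[C@H]2C(C)C)CO[Si](C)(C)C(C)(C)C)[C@H](C(=O)OC)[C@H]1C=C
F7 | step 39 | C9 acid of F6 | CC(C)[C@H]1CC[C@@](O[Si](C)(C)C(C)(C)C)(COC(=O)/C(=C/[C@H]2C=C(CO[Si](C)(C)C(C)(C)C)CC[C@H]2C(C)C)CO[Si](C)(C)C(C)(C)C)[C@H](C(=O)O)[C@H]1C=C
F8 | step 39 | C9 2-(tert-butoxycarbonyl)allyl ester of F7 | CC(C)[C@H]1CC[C@@](O[Si](C)(C)C(C)(C)C)(COC(=O)/C(=C/[C@H]2C=C(CO[Si](C)(C)C(C)(C)C)CC[C@H]2C(C)C)CO[Si](C)(C)C(C)(C)C)[C@H](C(=O)OCC(=C)C(=O)OC(C)(C)C)[C@H]1C=C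
F9 | step 39 | ring-B lactone, C4–OTBS analogue of 53 | CC(C)[C@H]1CC[C@@](O[Si](C)(C)C(C)(C)C)(COC(=O)/C(=C/[C@H]2C=C(CO[Si](C)(C)C(C)(C)C)CC[C@H]2C(C)C)CO[Si](C)(C)C(C)(C)C)[C@@H]2C(=O)OCC(C(=O)OC(C)(C)C)=C[C@@H]12
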